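(Readings and results come from a simulation for an exercise; noise was put on by code.)

The easy step came first: I treated the early loss of starting material in Tuesday's run as second order, and the rise of the reciprocal of [starting material] gave a slope I read as 6.16 M⁻¹ h⁻¹ at 6.00 h. The same reckoning read 13.7 M⁻¹ h⁻¹ at 25.0 h, so the course was no straight line, and I kept the early figure as an estimate of the second-order loss. Friday's run, with half the reagent, read 6.74 M⁻¹ h⁻¹ at 4.00 h.

in all of them: free catalyst 8.5 mM

| charge | starting material | reagent | capture agent | remark | time |
|---|---|---|---|---|---|
| Tuesday's | 0.050 M | 0.060 M | 5 mM | run made earlier |  |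
| Monday's | 0.070 M | 0.060 M | 5 mM | run made earlier |  |
| Saturday's | 0.11 M | 0.060 M | 5 mM | run made earlier |  |
| Friday's | 0.050 M | 0.030 M | 5 mM | run made earlier |  |
| spring | 0.050 M | 0.0600 M | 5.00 mM | one stirred flow tank at steady state, fed with the mixture as stated, mean residence time 25 h |  |
| midnight | 0.050 M | 0.0600 M | 5.00 mM | one stirred flow tank at steady state, fed with the mixture as stated, mean residence time 75.0 h |  |
| dawn | 0.050 M | 0.0600 M | 5.00 mM | a closed flask charged with all of it at once and left for 25 h | 25 h |
| dusk | 0.050 M (fed, over 20.0 h) | 0.0600 M | 5.00 mM | all but starting material at the start; starting material goes in evenly over 20.0 h, the run ends at 25 h | 25 h |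

- Tuesday's (time / h: target / %, starting material / %): 2.00: 0.1, 62.5; 6.00: 1.7, 35.1; 12.0: 8.8, 18.3; 20.0: 14.9, 10.8; 25.0: 17.0, 5.5
- Monday's (time / h: target / %, starting material / %): 3.00: 1.1, 43.7; 6.00: 1.9, 26.4; 10.0: 6.1, 17.3; 12.0: 6.5, 14.3; 15.0: 9.6, 11.3
- Saturday's (time / h: target / %, starting material / %): 1.33: 0.6, 54.0; 4.00: 0.9, 27.1; 8.00: 1.8, 16.3; 10.0: 3.4, 10.4; 15.0: 7.0, 7.6
- Friday's (time / h: target / %, starting material / %): 1.33: 0, 70.3; 4.00: 2.5, 42.6; 8.00: 3.8, 27.8; 10.0: 5.6, 20.3; 15.0: 11.4, 13.7

(standard deviation of a reading: 1 percentage point)

- the stated concentrations are those of everything mixed, before any reaction; amounts are the same in each set-up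
- the feed brings no volume worth counting
- the earlier runs were made in a closed, stirred flask

1. the set-up with the highest amount of target at the outlet or at the end, in percent of the starting material put in ("none" if the first two lie within 2 percentage points) (spring / midnight / dawn / dusk / none)
2. amount of target at the outlet or at the end, in percent of the starting material put in, spring
3. amount of target at the outlet or at the end, in percent of the starting material put in, midnight
4. amount of target at the outlet or at the end, in percent of the starting material put in, dawn
5. amount of target at the outlet or at the end, in percent of the starting material put in, dusk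

For the target I used a bench rule: after a lag, target equals a steady rate times the time. This ceiling rate, the target the catalyst turns out per hour while starting material stands above a border, I read from Monday's run between 6.00 h and 15.0 h as 0.599 mM h⁻¹, and Tuesday's run, with a smaller charge, read 0.592 mM h⁻¹ between 6.00 h and 12.0 h. Monday's first readings put the lag at 3.78 h.

The rule stopped working late in Tuesday's run: between 20.0 h and 25.0 h the target rose at 0.210 mM h⁻¹, about a third of the ceiling. Monday's run still held the ceiling at 7.91 mM of starting material, so I took that as the border.

In dusk the feed brings 2.50 mM h⁻¹, more than the ceiling removes, so I reckoned that [starting material] climbs until the second-order loss takes the difference, at 17.6 mM. Integrating that loss over the last hours gave 11.4 mM at the end, 1.44 times the border, so I expected the rule to hold and dusk to give 25.4 %. In midnight the ceiling would match 89.8 % of the feed, but that leaves 3.32 mM of starting material by my estimate, below the border, so I did not expect the ceiling to hold there.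

The forecast named midnight as best and gave spring 17 % (10 % to 26 %), midnight 42 % (28 % to 55 %) and dawn 17.5 % (15.5 % to 19.5 %). For dusk it gave 6 % (2 % to 11 %), well below my figure, on the ground that “slow feed keeps the intermediate low”.

The flasks gave 21.2 % in spring, 48.4 % in midnight, 16.4 % in dawn and 22.0 % in dusk.

    reagent + free catalyst → catalyst intermediate A (k = 29.0 M⁻¹ h⁻¹)
    catalyst intermediate A → catalyst intermediate B (k = 0.150 h⁻¹)
    starting material + catalyst intermediate B → catalyst intermediate C (k = 12.0 M⁻¹ h⁻¹)
    catalyst intermediate C → catalyst intermediate D (k = 0.620 h⁻¹)
    catalyst intermediate D → free catalyst + target (k = 2.50 h⁻¹)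
    2 starting material → self-condensation product (k = 2.90 M⁻¹ h⁻¹)
    capture agent + catalyst intermediate D → trapped intermediate (k = 8.00 M⁻¹ h⁻¹)

Midnight came highest, and dusk ran at 0.519 mM h⁻¹ after the lag, against the ceiling of 0.599 mM h⁻¹. Catalyst intermediate A has a half-life of 4.6 h by its turning into catalyst intermediate B, and catalyst intermediate B has 1.2 h with starting material held as charged in dawn. Midnight made target at 0.323 mM h⁻¹, about half of the ceiling.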